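C1 = lactone C=O, C2=C3 = ring alkene, C4H2, C5 = ring carbinol carbon (ring A = O1, C1–C5), C6=C7 = Z-alkene, C9 and C11 = carbinols, C13 = acetoxy carbon, C15 = benzylic carbon.
Cuts: O9–PMB; O13–acetyl together with C11–H (Evans–Tishchenko); C12–C13 (aldol); ring bond C3–C4 (metathesis, after moving the ring alkene to C3=C4); O1–C1 (esterification); C5–C6 (alkynylation); C8–C9 (propargylation).
Enabling feature: C5 of ring A carries O1 and sits between C4 and the Z-C6=C7 alkene. In the C3=C4 tautomer of ring A it is therefore a doubly allylic carbinol carbon, so ring A is the metathesis product of a vinyl carbinol but-3-enoate, and conjugation with C1=O draws the alkene back to C2=C3.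
Forward order: the C6–C12 chain comes first, then C4–C5 (acrolein), then C1–C3 (but-3-enoic acid). Ring A, the only ring to be built, closes in step 7; C13–C15/phenyl and the acetyl group are joined last.
Stereochemistry: C9 comes from chiral phosphoric acid catalysis, C5 from zinc/ProPhenol catalysis, and Z-C6=C7 from syn semihydrogenation. C13 follows from C9 by 1,5-anti induction, and C11 from C13 by an intramolecular hydride delivery that also places the acetate.

Key step: step 7

Assumption: the facial sense is taken as Re-face delivery for (R)-TRIP (step 2) and for (R,R)-ProPhenol (step 4); both are sold as either antipode, so the other one would be used if the sense proved opposite.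

Step 1
Reactants: 1 ethyl 2-(2-methyl-1,3-dioxolan-2-yl)acetate
Product: 2 ketal aldehyde [2-(2-methyl-1,3-dioxolan-2-yl)acetaldehyde]
Conditions: i-Bu2AlH, CH2Cl2, −78 °C; then aq potassium sodium tartrate
Reagents that add atoms: none
Why: Partial reduction of an ester with i-Bu2AlH stops at the aldehyde because the first hydride adduct persists at −78 °C until the quench, and the ketal is inert to hydride.

Step 2
Reactants: 2 ketal aldehyde; 3 allenylboronic acid pinacol ester
Product: 4 homopropargylic alcohol (2R)-1-(2-methyl-1,3-dioxolan-2-yl)pent-4-yn-2-ol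
Conditions: (R)-TRIP (chiral phosphoric acid, 10 mol%), 4 Å MS, toluene, −20 °C
Reagents that add atoms: none
Why: Chiral phosphoric acid catalysed propargylation with an allenylboronate runs as an SE2' addition through a closed six-membered transition state in which the phosphate binds the boronate oxygen and the formyl hydrogen and exposes the Re face of 2, which joins C8 to C9, sets C9 as R and gives the homopropargylic rather than the allenic alcohol.

Step 3
Reactants: 4 homopropargylic alcohol
Product: 5 PMB ether 2-{(2R)-2-[(4-methoxybenzyl)oxy]pent-4-yn-1-yl}-2-methyl-1,3-dioxolane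
Conditions: NaH, 4-MeOC6H4CH2Cl, Bu4NI (cat.), THF/DMF, 0 °C to rt
Reagents that add atoms: 4-methoxybenzyl chloride, COc1ccc(CCl)cc1
Why: Williamson etherification under basic conditions spares the acid-labile ketal and installs the benzyl-type ether that the later 1,5-anti induction needs.

Step 4
Reactants: 5 PMB ether; 6 acrolein
Product: 8 enynol (3S,7R)-7-[(4-methoxybenzyl)oxy]-8-(2-methyl-1,3-dioxolan-2-yl)oct-1-en-4-yn-3-ol, via methylzinc acetylide 7 (not isolated)
Conditions: Zn(CH3)2, (R,R)-ProPhenol (10 mol%), Ph3P=O (20 mol%), toluene, rt; then 6, 0 °C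
Reagents that add atoms: dimethylzinc, C[Zn]C (its atoms stay only in 7)
Why: Catalytic asymmetric alkynylation of an enal with the dinuclear zinc ProPhenol complex binds acrolein on one zinc and delivers the alkynyl group of 7 from the other to the Re face in a 1,2-fashion, which joins C5 to C6 and sets C5 as S under catalyst control, the remote C9 centre having no influence.

Step 5
Reactants: 8 enynol
Product: 9 dienol (3S,4Z,7R)-7-[(4-methoxybenzyl)oxy]-8-(2-methyl-1,3-dioxolan-2-yl)octa-1,4-dien-3-ol
Conditions: H2 (1 atm, stopped after 1 equiv), Pd/CaCO3 poisoned with Pb(OAc)2 (Lindlar catalyst), quinoline, EtOAc, rt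
Reagents that add atoms: none
Why: Lindlar semihydrogenation delivers H2 in a syn fashion to the strongly adsorbed alkyne and so gives the Z-C6=C7 alkene, and stopping after one equivalent spares the vinyl group, the PMB ether and the allylic C–O bond.

Step 6
Reactants: 9 dienol; 10 but-3-enoic acid
Product: 11 triene ester (3S,4Z,7R)-7-[(4-methoxybenzyl)oxy]-8-(2-methyl-1,3-dioxolan-2-yl)octa-1,4-dien-3-yl but-3-enoate
Conditions: DCC, DMAP (5 mol%), CH2Cl2, 0 °C
Reagents that add atoms: none
Why: Steglich esterification at 0 °C with only catalytic DMAP acylates the single free hydroxyl with retention at C5 and keeps the but-3-enoate from slipping into conjugation.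

Step 7
Reactants: 11 triene ester
Product: 13 conjugated lactone (6S)-6-{(1Z,4R)-4-[(4-methoxybenzyl)oxy]-5-(2-methyl-1,3-dioxolan-2-yl)pent-1-en-1-yl}-5,6-dihydro-2H-pyran-2-one, via deconjugated lactone 12 (not isolated)
Conditions: (H2IMes)(PCy3)Cl2Ru=CHPh (second-generation Grubbs catalyst, 3 mol%), 1,4-benzoquinone (10 mol%), CH2Cl2 (2 mM), 40 °C, argon sparge; then DBU (0.3 equiv), 0 °C to rt, same flask
Reagents that add atoms: none
Why: The ruthenium benzylidene initiates on the unhindered terminal alkene of the but-3-enoate to give the alkylidene Ru=C3, which undergoes [2+2] cycloaddition and cycloreversion with the vinyl group on C5, so that C3 and C4 are joined, ring A (O1, C1–C5) is closed and ethylene leaves; the closest known reaction type is ring-closing metathesis of allylic but-3-enoates to 3,6-dihydro-2H-pyran-2-ones. The mode of closure is a six-ring diene metathesis in which the new C3=C4 alkene is endocyclic and therefore necessarily cis. No stereocentre is created: C5 and C9 are not touched, and the configuration of C5 in 11 is carried into 13 because the later proton shift involves only C2 and C4. The step needs site selectivity, since closure onto C6=C7 would also give a six-membered ring: the monosubstituted vinyl group reacts much faster than the 1,2-disubstituted, allylically branched Z-alkene, high dilution suppresses dimerisation, and 1,4-benzoquinone suppresses ruthenium hydride species that would isomerise the but-3-enoate or the Z-alkene. Catalytic DBU then removes the doubly activated C2–H of 12 and the dienolate is reprotonated at C4, a prototropic shift driven by conjugation with C1=O that turns the new C3=C4 double bond into the C3–C4 single bond of the target ring. Substoichiometric base, low temperature and short contact keep the dienolate concentration low, so that eliminative opening of ring A to a trienoic acid should not compete.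

Step 8
Reactants: 13 conjugated lactone
Product: 14 lactone methyl ketone (6S)-6-{(1Z,4R)-4-[(4-methoxybenzyl)oxy]-6-oxohept-1-en-1-yl}-5,6-dihydro-2H-pyran-2-one
Conditions: PPTS (cat.), acetone/H2O, 50 °C
Reagents that add atoms: water, O
Why: Acid-catalysed ketal hydrolysis works here because the dioxolane of a dialkyl ketone is far more labile than the PMB ether, the lactone or the allylic C5–O1 bond, and the buffered acid is too weak to eliminate the β-alkoxy group.

Step 9
Reactants: 14 lactone methyl ketone; 15 3-phenylpropanal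
Product: 17 aldol adduct (6S)-6-{(1Z,4R,8R)-8-hydroxy-4-[(4-methoxybenzyl)oxy]-6-oxo-10-phenyldec-1-en-1-yl}-5,6-dihydro-2H-pyran-2-one, via dicyclohexylboron enolate 16 (not isolated)
Conditions: (c-C6H11)2BCl, Et3N, Et2O, 0 °C; then 15, −78 °C; then MeOH, pH 7 buffer, H2O2, 0 °C
Reagents that add atoms: chlorodicyclohexylborane, ClB(C1CCCCC1)C1CCCCC1 (its atoms stay only in 16)
Why: In this boron-mediated aldol reaction of a β-alkoxy methyl ketone the reagent pair enolises the ketone on its methyl side in preference to the lactone, and the boat-like transition state stabilised by a formyl hydrogen bond to the C9 ether oxygen gives 1,5-anti induction, so that C12–C13 is formed and C13 is set as R by C9.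

Step 10
Reactants: 17 aldol adduct; 18 acetaldehyde
Product: 19 acetate (6S)-6-{(1Z,4R,6R,8R)-8-acetoxy-6-hydroxy-4-[(4-methoxybenzyl)oxy]-10-phenyldec-1-en-1-yl}-5,6-dihydro-2H-pyran-2-one
Conditions: SmI2 (0.3 equiv), 18 (excess), THF, −10 °C
Reagents that add atoms: none
Why: In the Evans–Tishchenko reduction the C13 hydroxyl forms a hemiacetal with acetaldehyde, trivalent samarium ties it to the C11 ketone in a chair-like bicyclic transition state and the hemiacetal hydride is delivered intramolecularly, which sets C11 as R (1,3-anti to C13, hence syn to C9) and leaves the natural acetate on O13 in the same event.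

Step 11
Reactants: 19 acetate
Product: 20 target (6S)-6-[(1Z,4R,6R,8R)-8-acetoxy-4,6-dihydroxy-10-phenyldec-1-en-1-yl]-5,6-dihydro-2H-pyran-2-one
Conditions: DDQ, CH2Cl2/pH 7 buffer, 0 °C
Reagents that add atoms: none
Why: Oxidative PMB cleavage proceeds by hydride abstraction from the electron-rich benzylic position and hydrolysis of the oxocarbenium ion, while the acetate, the enoate and the Z-alkene are not oxidised and the buffer suppresses acetyl migration.

Compound list
1 | ethyl 2-(2-methyl-1,3-dioxolan-2-yl)acetate | CCOC(=O)CC1(C)OCCO1 | starting material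
2 | 2-(2-methyl-1,3-dioxolan-2-yl)acetaldehyde | O=CCC1(C)OCCO1 | intermediate
3 | allenylboronic acid pinacol ester [4,4,5,5-tetramethyl-2-(propa-1,2-dien-1-yl)-1,3,2-dioxaborolane] | C=C=CB1OC(C)(C)C(C)(C)O1 | starting material
4 | (2R)-1-(2-methyl-1,3-dioxolan-2-yl)pent-4-yn-2-ol | C#CC[C@@H](O)CC1(C)OCCO1 | intermediate
5 | 2-{(2R)-2-[(4-methoxybenzyl)oxy]pent-4-yn-1-yl}-2-methyl-1,3-dioxolane | C#CC[C@@H](OCc1ccc(OC)cc1)CC1(C)OCCO1 | intermediate
6 | acrolein (prop-2-enal) | C=CC=O | starting material
7 | methylzinc acetylide of 5 (not isolated) | C[Zn]C#CC[C@@H](OCc1ccc(OC)cc1)CC1(C)OCCO1 | intermediate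
8 | (3S,7R)-7-[(4-methoxybenzyl)oxy]-8-(2-methyl-1,3-dioxolan-2-yl)oct-1-en-4-yn-3-ol | C=C[C@H](O)C#CC[C@@H](OCc1ccc(OC)cc1)CC1(C)OCCO1 | intermediate
9 | (3S,4Z,7R)-7-[(4-methoxybenzyl)oxy]-8-(2-methyl-1,3-dioxolan-2-yl)octa-1,4-dien-3-ol | C=C[C@H](O)/C=C\C[C@@H](OCc1ccc(OC)cc1)CC1(C)OCCO1 | intermediate
10 | but-3-enoic acid (vinylacetic acid) | C=CCC(=O)O | starting material
11 | (3S,4Z,7R)-7-[(4-methoxybenzyl)oxy]-8-(2-methyl-1,3-dioxolan-2-yl)octa-1,4-dien-3-yl but-3-enoate | C=CCC(=O)O[C@@H](C=C)/C=C\C[C@@H](OCc1ccc(OC)cc1)CC1(C)OCCO1 | intermediate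
12 | (6R)-6-{(1Z,4R)-4-[(4-methoxybenzyl)oxy]-5-(2-methyl-1,3-dioxolan-2-yl)pent-1-en-1-yl}-3,6-dihydro-2H-pyran-2-one (6R by the CIP rules, same spatial arrangement at C5 as in 11 and 13; not isolated) | CC1(OCCO1)C[C@H](OCc1ccc(OC)cc1)C/C=C\[C@@H]1C=CCC(=O)O1 | intermediate
13 | (6S)-6-{(1Z,4R)-4-[(4-methoxybenzyl)oxy]-5-(2-methyl-1,3-dioxolan-2-yl)pent-1-en-1-yl}-5,6-dihydro-2H-pyran-2-one | CC1(OCCO1)C[C@H](OCc1ccc(OC)cc1)C/C=C\[C@@H]1CC=CC(=O)O1 | intermediate
14 | (6S)-6-{(1Z,4R)-4-[(4-methoxybenzyl)oxy]-6-oxohept-1-en-1-yl}-5,6-dihydro-2H-pyran-2-one | CC(=O)C[C@H](OCc1ccc(OC)cc1)C/C=C\[C@@H]1CC=CC(=O)O1 | intermediate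
15 | 3-phenylpropanal | O=CCCc1ccccc1 | starting material
16 | dicyclohexylboron enolate of 14, enolised toward C12 (not isolated) | C=C(OB(C1CCCCC1)C1CCCCC1)C[C@H](OCc1ccc(OC)cc1)C/C=C\[C@@H]1CC=CC(=O)O1 | intermediate
17 | (6S)-6-{(1Z,4R,8R)-8-hydroxy-4-[(4-methoxybenzyl)oxy]-6-oxo-10-phenyldec-1-en-1-yl}-5,6-dihydro-2H-pyran-2-one | O[C@H](CCc1ccccc1)CC(=O)C[C@H](OCc1ccc(OC)cc1)C/C=C\[C@@H]1CC=CC(=O)O1 | intermediate
18 | acetaldehyde | CC=O | starting material
19 | (6S)-6-{(1Z,4R,6R,8R)-8-acetoxy-6-hydroxy-4-[(4-methoxybenzyl)oxy]-10-phenyldec-1-en-1-yl}-5,6-dihydro-2H-pyran-2-one | CC(=O)O[C@H](CCc1ccccc1)C[C@H](O)C[C@H](OCc1ccc(OC)cc1)C/C=C\[C@@H]1CC=CC(=O)O1 | intermediate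
20 | (6S)-6-[(1Z,4R,6R,8R)-8-acetoxy-4,6-dihydroxy-10-phenyldec-1-en-1-yl]-5,6-dihydro-2H-pyran-2-one | CC(=O)O[C@H](CCc1ccccc1)C[C@H](O)C[C@H](O)C/C=C\[C@@H]1CC=CC(=O)O1 | target

Total step count: 11. Longest linear sequence: 11 steps (1 to 20).

Steps most likely to fail

Step 7. Three processes may intervene:
- The Ru=C3 alkylidene may close onto C6=C7, which also gives a six-membered ring and cuts off the side chain.
- Secondary metathesis may erode the Z geometry.
- The dienolate may open ring A by elimination during the base stage.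

The fallback sets out from 5 and comes back at 13. It closes ring A at C2=C3, already in conjugation, so no base is needed. Compound 5 is deprotonated with n-BuLi and formylated with DMF to give the ynal F1. Brown allylboration with (−)-Ipc2B(allyl), made from (+)-α-pinene, adds the allyl group to the Si face and gives the homoallylic propargylic alcohol F2 with C5 as S. Lindlar semihydrogenation gives the Z-dienol F3. Acryloyl chloride and i-Pr2NEt give the acrylate F4. Ring-closing metathesis with (H2IMes)(PCy3)Cl2Ru=CHPh (second-generation Grubbs catalyst) then delivers 13.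

Step 4. Facial selectivity may be poor with the small, unsubstituted enal, and acrolein may be lost by polymerisation during the slow zinc-catalysed addition. The fallback sets out from 5 and comes back at 8. It replaces catalytic induction by resolution. Compound 5 is deprotonated with n-BuLi and added to 6 without stereocontrol to give the C5-epimeric enynol mixture F5. Kinetic resolution with Candida antarctica lipase B and vinyl acetate should acetylate the epimer that places the vinyl group in the medium-sized pocket, giving the (3R)-acetate F6. The unreacted (3S)-alcohol, which is 8, is separated by chromatography.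

Step 11. Three processes may intervene:
- The benzylic oxocarbenium ion may be captured by the neighbouring C11 hydroxyl instead of water.
- The material so formed may be over-oxidised.
- The acetyl group may migrate from O13 to O11 during work-up.

The fallback sets out from 19 and comes back at 20. It makes the intramolecular capture the intended path. DDQ with 4 Å MS in dry CH2Cl2 converts 19 into the all-equatorial 4-methoxybenzylidene acetal F7 of the syn-9,11-diol. Aqueous acetic acid at rt then hydrolyses the acetal to 20 without touching the acetate or ring A.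

Further compounds
F1 | step 7 | (5R)-5-[(4-methoxybenzyl)oxy]-6-(2-methyl-1,3-dioxolan-2-yl)hex-2-ynal | O=CC#CC[C@@H](OCc1ccc(OC)cc1)CC1(C)OCCO1
F2 | step 7 | (4S,8R)-8-[(4-methoxybenzyl)oxy]-9-(2-methyl-1,3-dioxolan-2-yl)non-1-en-5-yn-4-ol | C=CC[C@H](O)C#CC[C@@H](OCc1ccc(OC)cc1)CC1(C)OCCO1
F3 | step 7 | (4S,5Z,8R)-8-[(4-methoxybenzyl)oxy]-9-(2-methyl-1,3-dioxolan-2-yl)nona-1,5-dien-4-ol | C=CC[C@H](O)/C=C\C[C@@H](OCc1ccc(OC)cc1)CC1(C)OCCO1
F4 | step 7 | (4S,5Z,8R)-8-[(4-methoxybenzyl)oxy]-9-(2-methyl-1,3-dioxolan-2-yl)nona-1,5-dien-4-yl acrylate | C=CC(=O)O[C@@H](CC=C)/C=C\C[C@@H](OCc1ccc(OC)cc1)CC1(C)OCCO1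
F5 | step 4 | (7R)-7-[(4-methoxybenzyl)oxy]-8-(2-methyl-1,3-dioxolan-2-yl)oct-1-en-4-yn-3-ol, mixture of C3 epimers | C=CC(O)C#CC[C@@H](OCc1ccc(OC)cc1)CC1(C)OCCO1
F6 | step 4 | (3R,7R)-7-[(4-methoxybenzyl)oxy]-8-(2-methyl-1,3-dioxolan-2-yl)oct-1-en-4-yn-3-yl acetate | C=C[C@@H](OC(C)=O)C#CC[C@@H](OCc1ccc(OC)cc1)CC1(C)OCCO1
F7 | step 11 | 9,11-O-(4-methoxybenzylidene) acetal of 20 (2,4,6-cis, all-equatorial 1,3-dioxane) | CC(=O)O[C@H](CCc1ccccc1)C[C@H]1C[C@@H](C/C=C\[C@@H]2CC=CC(=O)O2)O[C@@H](c2ccc(OC)cc2)O1
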